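**Assumption:** the target has no stereocentre and no configurable double bond (both C=C bonds are endocyclic), so it is achiral; "single enantiomer" needs no stereocontrol and the route delivers the given constitution. Step 4 is a proposed, untested transformation; the other steps are standard.

## Retrosynthetic overview

1. Target 10 ← late O-debenzylation of the 6-O-benzyl ether 9.
2. 9 ← C3–O bond: dehydrogenative C3–H/O–H coupling of coumarin 7 with umbelliferone 8 (the new step; both coumarin rings are intact before the union).
3. 7 ← Wittig olefination/lactonisation of salicylaldehyde 4 (the only ring formed in the route: the pyranone of the 6,7-dioxygenated coumarin).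
4. 4 ← ortho-formylation of phenol 3 ← Baeyer–Villiger oxidation of O-benzylvanillin 1; the umbelliferone ring system is bought.

## Route

Step 1
Reactants: 1 4-(benzyloxy)-3-methoxybenzaldehyde (O-benzylvanillin)
Product: 3 4-(benzyloxy)-3-methoxyphenol, via 4-(benzyloxy)-3-methoxyphenyl formate 2 (not isolated)
Conditions: mCPBA (1.3 equiv), CH2Cl2, 0 °C → rt; then K2CO3 (cat.), MeOH, rt
Reagents that add atoms: mCPBA (3-chloroperoxybenzoic acid), O=C(OO)c1cccc(Cl)c1
Why: Baeyer–Villiger (Dakin-type) oxidation in which the electron-rich p-alkoxyaryl group migrates to give the aryl formate, which is cleaved by base-catalysed methanolysis; the benzyl and methyl ethers are inert and no stereocentre is formed.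

Step 2
Reactants: 3 4-(benzyloxy)-3-methoxyphenol
Product: 4 5-(benzyloxy)-2-hydroxy-4-methoxybenzaldehyde
Conditions: MgCl2 (1.5 equiv), Et3N (3.75 equiv), (CH2O)n (6.75 equiv), MeCN, reflux; aq. HCl work-up
Reagents that add atoms: paraformaldehyde (formaldehyde), C=O
Why: Magnesium phenoxide-directed ortho-formylation (Casnati–Skattebøl) is strictly ortho-selective and takes the unhindered ortho position para to OMe rather than the one flanked by OH and OMe; a second formaldehyde accepts the hydride, and no stereocentre is formed.

Step 3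
Reactants: 4 5-(benzyloxy)-2-hydroxy-4-methoxybenzaldehyde
Product: 7 6-(benzyloxy)-7-methoxy-2H-chromen-2-one, via ethyl (E)-3-[5-(benzyloxy)-2-hydroxy-4-methoxyphenyl]prop-2-enoate 5 (not isolated), via ethyl (Z)-3-[5-(benzyloxy)-2-hydroxy-4-methoxyphenyl]prop-2-enoate 6 (not isolated)
Conditions: Ph3P=CHCO2Et (1.3 equiv), PhNEt2, reflux (ca. 215 °C), 4 h
Reagents that add atoms: ethyl (triphenylphosphoranylidene)acetate, CCOC(=O)C=P(c1ccccc1)(c1ccccc1)c1ccccc1
Why: Wittig olefination of the salicylaldehyde gives the 2-hydroxycinnamate, whose E isomer isomerises thermally to the Z isomer, which lactonises with loss of ethanol (classical one-pot coumarin synthesis); the ring alkene geometry is fixed by the ring and no stereocentre is formed.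

Step 4
Reactants: 7 6-(benzyloxy)-7-methoxy-2H-chromen-2-one; 8 7-hydroxy-2H-chromen-2-one (umbelliferone, 3 equiv)
Product: 9 6-(benzyloxy)-7-methoxy-3-[(2-oxo-2H-chromen-7-yl)oxy]-2H-chromen-2-one
Conditions: 9-mesityl-3,6-di-tert-butyl-10-phenylacridinium BF4 (5 mol%), Co(dmgH)2(py)Cl (5 mol%), MeCN (0.05 M), 450 nm LEDs, Ar, 25 °C, no base
Reagents that add atoms: none
Why: Proposed new method: acceptorless dehydrogenative C3–H aryloxylation of a coumarin, in which the excited acridinium (E*red ≈ +2.0 V vs SCE) oxidises the dialkoxycoumarin 7 (estimated Eox ≈ +1.5 V) in preference to neutral, electron-poor 8; the phenol O–H of 8 then adds to the radical cation at C3 (vinylogous para to the 7-OMe, anti-Markovnikov sense) because this leaves a C4 benzylic radical stabilised by the p-methoxyaryl ring, and the cobaloxime removes the C3 hydrogen (radical capture/β-H elimination or HAT), restoring the C3=C4 bond and releasing H2 while the reduced acridine radical returns the cobalt to its working state; the closest known reaction types are acridinium-photocatalysed anti-Markovnikov hydroetherification of styrenes and acridinium/cobaloxime dehydrogenative C–H alkoxylation or azolation of styrenes, which have not been shown for coumarins (cinnamate-type alkenes) or with phenol O-nucleophiles; no stereocentre is formed.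

Step 5
Reactants: 9 6-(benzyloxy)-7-methoxy-3-[(2-oxo-2H-chromen-7-yl)oxy]-2H-chromen-2-one
Product: 10 6-hydroxy-7-methoxy-3-[(2-oxo-2H-chromen-7-yl)oxy]-2H-chromen-2-one (target)
Conditions: BCl3 (3 equiv), C6HMe5 (5 equiv), CH2Cl2, −78 °C; then MeOH/CHCl3 quench, aq. work-up
Reagents that add atoms: none
Why: Lewis-acid-mediated aryl benzyl ether cleavage with pentamethylbenzene as a non-Lewis-basic benzyl cation scavenger is selective at −78 °C over the aryl methyl ether, the aryl vinyl ether and both lactones, and avoids hydrogenation of the coumarin C3=C4 bonds; no stereocentre is involved.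

## Compound list

1 | 4-(benzyloxy)-3-methoxybenzaldehyde (O-benzylvanillin) | COc1cc(C=O)ccc1OCc1ccccc1 | starting material
2 | 4-(benzyloxy)-3-methoxyphenyl formate | COc1cc(OC=O)ccc1OCc1ccccc1 | intermediate
3 | 4-(benzyloxy)-3-methoxyphenol | COc1cc(O)ccc1OCc1ccccc1 | intermediate
4 | 5-(benzyloxy)-2-hydroxy-4-methoxybenzaldehyde | COc1cc(O)c(C=O)cc1OCc1ccccc1 | intermediate
5 | ethyl (E)-3-[5-(benzyloxy)-2-hydroxy-4-methoxyphenyl]prop-2-enoate | CCOC(=O)/C=C/c1cc(OCc2ccccc2)c(OC)cc1O | intermediate
6 | ethyl (Z)-3-[5-(benzyloxy)-2-hydroxy-4-methoxyphenyl]prop-2-enoate | CCOC(=O)/C=C\c1cc(OCc2ccccc2)c(OC)cc1O | intermediate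
7 | 6-(benzyloxy)-7-methoxy-2H-chromen-2-one | COc1cc2oc(=O)ccc2cc1OCc1ccccc1 | intermediate
8 | 7-hydroxy-2H-chromen-2-one (umbelliferone) | O=c1ccc2ccc(O)cc2o1 | starting material
9 | 6-(benzyloxy)-7-methoxy-3-[(2-oxo-2H-chromen-7-yl)oxy]-2H-chromen-2-one | COc1cc2oc(=O)c(Oc3ccc4ccc(=O)oc4c3)cc2cc1OCc1ccccc1 | intermediate
10 | 6-hydroxy-7-methoxy-3-[(2-oxo-2H-chromen-7-yl)oxy]-2H-chromen-2-one | COc1cc2oc(=O)c(Oc3ccc4ccc(=O)oc4c3)cc2cc1O | target

## Step count and risks

Total step count: 5. Longest linear sequence: 5 steps (1 → 10); umbelliferone 8 is used as bought.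

The three steps most likely to fail:

**Step 4 (proposed new method).** Risks are nucleophile attack on the arene ring (C5/C8) instead of C3, C- rather than O-attack by 8, competitive oxidation of 8, and oxidative damage to the benzyl ether. The fallback uses only known chemistry; it sets out from compound 4 (with commercial 8) and comes back at compound 9. Umbelliferone 8 is O-alkylated with ethyl bromoacetate (K2CO3, acetone, reflux) to ethyl [(2-oxo-2H-chromen-7-yl)oxy]acetate F1. Acid hydrolysis (aq. HCl/AcOH, reflux) gives [(2-oxo-2H-chromen-7-yl)oxy]acetic acid F2. Perkin–Oglialoro condensation of F2 with salicylaldehyde 4 (Ac2O, Et3N, 120 °C) proceeds through the O-acylated aldehyde 4-(benzyloxy)-2-formyl-5-methoxyphenyl [(2-oxo-2H-chromen-7-yl)oxy]acetate F3, whose intramolecular aldol condensation and dehydration give 9 directly. The aryloxy group is thus carried in with the C2–C3 unit, and coumarin 7 is not needed.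

**Step 3 (215 °C Wittig/isomerisation/lactonisation).** Risks are incomplete E→Z isomerisation and thermal loss of the benzyl group. The fallback sets out from compound 4 and comes back at compound 7. Knoevenagel condensation of 4 with Meldrum's acid (cat. piperidine/AcOH, EtOH, reflux) gives 6-(benzyloxy)-7-methoxy-2-oxo-2H-chromene-3-carboxylic acid F4; the cis geometry is enforced by lactonisation, so no isomerisation is needed. Protodecarboxylation (Cu powder, quinoline, 200 °C, or Ag2CO3/AcOH in DMSO at 120 °C) then gives 7.

**Step 5 (late debenzylation).** Risks are competing chelation-assisted cleavage of the neighbouring 7-OMe and poor solubility of the bis-coumarin at −78 °C. The fallback changes the protecting-group plan; it sets out from compound 4 and comes back at compound 10. The benzyl group is removed at the simple aldehyde stage (H2, Pd/C, EtOAc, rt, monitored) to give 2,5-dihydroxy-4-methoxybenzaldehyde F5. Perkin condensation of F5 with [(2-oxo-2H-chromen-7-yl)oxy]acetic acid F2 (made as in the step 4 fallback) in Ac2O/Et3N at 120 °C builds the coumarin and acetylates the remaining phenol, giving 7-methoxy-2-oxo-3-[(2-oxo-2H-chromen-7-yl)oxy]-2H-chromen-6-yl acetate F6. Mild acid hydrolysis (aq. HCl, acetone, 50 °C) then gives 10.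

## Further compounds

F1 | step 4 | ethyl [(2-oxo-2H-chromen-7-yl)oxy]acetate | CCOC(=O)COc1ccc2ccc(=O)oc2c1
F2 | step 4 | [(2-oxo-2H-chromen-7-yl)oxy]acetic acid | O=C(O)COc1ccc2ccc(=O)oc2c1
F3 | step 4 | 4-(benzyloxy)-2-formyl-5-methoxyphenyl [(2-oxo-2H-chromen-7-yl)oxy]acetate | O=Cc1cc(OCc2ccccc2)c(OC)cc1OC(=O)COc1ccc2ccc(=O)oc2c1
F4 | step 3 | 6-(benzyloxy)-7-methoxy-2-oxo-2H-chromene-3-carboxylic acid | COc1cc2oc(=O)c(C(=O)O)cc2cc1OCc1ccccc1
F5 | step 5 | 2,5-dihydroxy-4-methoxybenzaldehyde | COc1cc(O)c(C=O)cc1O
F6 | step 5 | 7-methoxy-2-oxo-3-[(2-oxo-2H-chromen-7-yl)oxy]-2H-chromen-6-yl acetate | COc1cc2oc(=O)c(Oc3ccc4ccc(=O)oc4c3)cc2cc1OC(C)=O
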